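Readings and results were computed with constants of no real substance; the scatter is artificial.

Per molar is the unit of a second-order rate constant multiplied by a time constant, and I reckoned this flask in it.

| flask | substrate | coupling partner | free catalyst | temperature | remark | time |
|---|---|---|---|---|---|---|
| Thursday's | 0.53 M | 0.318 M | 0.27 mM | 80 °C | the very flask that is asked about, followed so far |  |
| Sunday's | 0.80 M | 0.318 M | 0.27 mM | 80 °C | run made earlier |  |
| flask | 0.53 M | 0.318 M | 0.27 mM | 80 °C |  | 5.0 d |

Thursday's flask and Sunday's run differ in substrate, so together they show how far one reckoning stretches.

- Thursday's (time / d: product / %): 0.250: 26.4; 0.833: 42.3; 1.25: 43.0; 2.00: 50.1; 3.00: 48.9; 4.00: 49.6; 5.00: 48.7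
- Sunday's (time / h: product / %): 2.00: 10.8; 3.00: 12.6; 4.00: 16.6; 6.00: 20.1; 10.0: 26.2; 15.0: 28.3; 25.0: 32.5

(scatter of a reading: 1 percentage point)

- alder: at 5.0 d raise the temperature by 15 K, then wait 10 d
- oak: change nothing and wait 10 d more
- ash: at 5.0 d take out 90% of the product then present, then wait 10 d
- cedar: at 5.0 d add coupling partner, 50.0% of the amount charged, then wait 10 d
- birch: at 5.0 d add free catalyst, 100% of the amount charged, then wait 10 d

- product, in percent of the substrate first charged, at 5.0 d
- what to do for the largest gain in product; "none" if nothing gains more than 2 percentage points (alder / oak / ash / cedar / birch / none)
- product present, with what was taken out counted in, in percent of the substrate first charged, after alder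
- product present, with what was taken out counted in, in percent of the substrate first charged, after ash

- removed product is counted in
- the numbers in the tables scatter with a standard deviation of 1 percentage point
- the earlier runs do not show what temperature does; that part of a forecast is a guess
- additions bring no volume worth counting

Thursday's flask held 49.3% over its last four readings, or 0.261 M of product. But 0.0566 M of coupling partner, the limiting reagent, stood beside it, so the flask halted short of the 60.0% its charge allows.

I therefore took the halt for free catalyst dying on a first-order clock. Each bit of product divided by substrate times coupling partner then sums to rate constant times catalyst time constant. This catalyst budget, the logarithm of (partner charge × substrate left)/(substrate charge × partner left) over the difference of the charges, came to 4.94 M⁻¹.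

That was the late end. At the early end, the first reading had used 1.29 M⁻¹, which is 26.1% of the budget, and that reads as a catalyst half-life of 0.573 d. Sunday's run, with more substrate, had used 2.71 M⁻¹ by its last reading at 25.0 h. At that half-life this reads as a budget of 3.79 M⁻¹, smaller than Thursday's 4.94 M⁻¹, so I kept the budget for this flask's substrate charge and did not carry it to Sunday's.

At 5.0 d that half-life leaves 0.235% of the free catalyst, so I expected each option without fresh catalyst to stay near the plateau, with heat a guess. Fresh catalyst doubles this flask's budget, and the same formula then gave me 56.8%.

The forecast gave 49.3% now, birch as best, 49.6% after alder and 49.6% after ash, on the ground: “That points to catalyst dying”.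

The flask gave 50.4%. With birch it gained 7.2 percentage points, reaching 57.6%, more than any other option, while alder ended at 50.4% and ash at 50.5%.

    substrate + coupling partner + free catalyst → product + free catalyst, rate k1*[substrate]*[coupling partner]*[free catalyst]/(1 + ([substrate]/sat1)) (1.00 M, k = 1200 M⁻² h⁻¹, Ea = 43.0 kJ mol⁻¹)
    free catalyst → spent catalyst (k = 0.0450 h⁻¹, Ea = 118 kJ mol⁻¹)
    (constants at 80 °C)

On this flask the doubled budget had given 56.8% against the 57.6% found. Carried to the neighbour charged with 0.13 M of coupling partner, substrate as in the recipe, the budget of 4.94 M⁻¹ gives 21.9% of product. That neighbour holds 21.9% at 5.00 d, with 78.1% of its substrate and 11% of its coupling partner left.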